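## Assumptions (one line each)
- Commercial: 3-(TBDPSO)propan-1-ol, 1-bromo-1-methylcyclopropane, (1-methylcyclopropyl)methanol, (R)-3-methylcyclohexanone and 3-bromofuran-2(5H)-one.
- Kinetic LDA enolisation of 3-methylcyclohexanone favours the remote (C6) enolate; the minor achiral 3-methylcyclohex-2-enone is removed by chromatography after step 9.
- The SMILES corresponds to (4R,5R): the C4 methyl is trans to the C5 methyl, and the chain is cis to the C5 methyl.

## Retrosynthetic overview
1. Disconnect the butenolide C3–CH2 bond (Negishi) to alkyl iodide **19** plus 3-bromobutenolide **20**. The only ring that has to be built, the butenolide, is installed last as a pre-formed unit.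
2. Enone **17** comes from a retro-Dauben–Michno 1,3-carbonyl transposition of 6,6-disubstituted 5-methylcyclohex-2-enone **15**. The C4/C5 stereocentre pair comes from two α′-alkylations of chiral-pool (R)-5-methylcyclohexenone **13**: the whole side chain first, then MeI, both anti to the C5 methyl.
3. The E,E-chain iodide comes from two iterations of the Julia–Johnson 1-methylcyclopropylcarbinol → (E)-homoallylic bromide opening, starting from TBDPS-propanol.
4. Bold choices: the full C21 chain goes in on the first enolate alkylation, and the transposition is run with the polyene in place.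

## Route

**Step 1**
Reactants: 1, 3-(TBDPSO)propan-1-ol
Product: 2, 3-(TBDPSO)propanal
Conditions: DMP, NaHCO3, CH2Cl2, 0→23 °C
Reagents that add atoms: none
Why: Dess–Martin oxidation of a primary alcohol; no stereocentres.

**Step 2**
Reactants: 3, 1-bromo-1-methylcyclopropane; 2
Product: 4, 3-(TBDPSO)-1-(1-methylcyclopropyl)propan-1-ol
Conditions: 3, t-BuLi (2 equiv), Et2O, −78 °C; then 2, −78 °C
Reagents that add atoms: none
Why: Br/Li exchange then 1,2-addition of the cyclopropyllithium to the aldehyde; the new carbinol centre is transient and destroyed in step 3.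

**Step 3**
Reactant: 4
Product: 5, (E)-1-bromo-6-(TBDPSO)-3-methylhex-3-ene
Conditions: 48% aq HBr, ZnBr2 (cat.), CH2Cl2, 0 °C
Reagents that add atoms: hydrogen bromide, Br
Why: Julia–Johnson cyclopropylcarbinyl→homoallyl ring opening; the cation opens with the chain trans to the new CH2CH2Br arm, giving the E-trisubstituted alkene (expected ≥95:5). TBDPS is acid-stable.

**Step 4**
Reactant: 6, (1-methylcyclopropyl)methanol
Product: 7, 1-methylcyclopropane-1-carbaldehyde
Conditions: DMP, CH2Cl2, 0 °C (volatile, used as a crude solution)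
Reagents that add atoms: none
Why: Dess–Martin oxidation gives a non-enolisable aldehyde suited to Grignard addition.

**Step 5**
Reactants: 5; 7
Product: 8, (E)-4-methyl-1-(1-methylcyclopropyl)-7-(TBDPSO)hept-4-en-1-ol
Conditions: (i) 5, Mg, I2 (cat.), THF, 40 °C; (ii) 7, THF, −20→0 °C
Reagents that add atoms: none
Why: Grignard formation at the primary C–Br (the homoallyl Grignard does not close to cyclopropylcarbinyl) followed by aldehyde addition; the carbinol centre is transient.

**Step 6**
Reactant: 8
Product: 9, (3E,7E)-1-bromo-10-(TBDPSO)-3,7-dimethyldeca-3,7-diene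
Conditions: 48% aq HBr, ZnBr2 (cat.), CH2Cl2, 0 °C
Reagents that add atoms: hydrogen bromide, Br
Why: second Julia–Johnson opening, which sets the second E alkene with the head-to-tail isoprenoid orientation the target requires.

**Step 7**
Reactant: 9
Product: 10, the corresponding (3E,7E)-1-iodide
Conditions: NaI, acetone, 50 °C
Reagents that add atoms: sodium iodide, [Na+].[I-]
Why: Finkelstein SN2 at a primary bromide; the alkenes and silyl ether are untouched.

**Step 8**
Reactant: 11, (R)-3-methylcyclohexanone
Product: 12, (R)-TMS enol ether of 5-methylcyclohex-1-en-1-ol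
Conditions: LDA, THF, −78 °C; then TMSCl, −78→0 °C
Reagents that add atoms: chlorotrimethylsilane, C[Si](C)(C)Cl
Why: kinetic enolisation and O-silylation; the C5 stereocentre (chiral pool) is not involved.

**Step 9**
Reactant: 12
Product: 13, (R)-5-methylcyclohex-2-en-1-one
Conditions: Pd(OAc)2 (10 mol %), benzoquinone, MeCN, 23 °C
Reagents that add atoms: none
Why: Saegusa–Ito dehydrogenation; the only stereocentre is remote from the reacting centre and is preserved.

**Step 10**
Reactants: 13; 10
Product: 14, (5R,6S)-6-[chain]-5-methylcyclohex-2-en-1-one (R trans to Me)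
Conditions: 13, LDA, THF, −78 °C; then HMPA, 10, −78→−20 °C
Reagents that add atoms: none
Why: α′-alkylation of the cross-conjugated lithium enolate (the only α′ site is C6); axial attack anti to the C5 methyl gives the trans product, and this centre is re-enolised in step 11.

**Step 11**
Reactant: 14
Product: 15, (5R,6R)-6-methyl-6-[chain]-5-methylcyclohex-2-en-1-one
Conditions: LDA, THF, −78 °C; then MeI, HMPA, −78→0 °C
Reagents that add atoms: iodomethane, CI
Why: enolate alkylation; the C5 methyl is pseudo-axial because of A(1,2) strain with the C6 chain and blocks one face, so MeI adds anti to it. This sets the quaternary centre with Me trans and chain cis to the C5 methyl, as in the target, and it cannot epimerise afterwards.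

**Step 12**
Reactant: 15
Product: 16, tertiary allylic alcohol (1-methyl-1-hydroxy, 5R,6R; carbinol epimers)
Conditions: MeLi, THF, −78 °C
Reagents that add atoms: methyllithium, [Li]C
Why: 1,2-addition to the enone; the ketone has no α-H, so no enolisation, and the carbinol stereochemistry is lost in step 13.

**Step 13**
Reactant: 16
Product: 17, (4R,5R)-3,4,5-trimethyl-4-[(3E,7E)-10-(TBDPSO)-3,7-dimethyldeca-3,7-dien-1-yl]cyclohex-2-en-1-one
Conditions: PCC, NaOAc, CH2Cl2, 23 °C
Reagents that add atoms: none
Why: Dauben–Michno oxidative 1,3-transposition moves the carbonyl to the former β-carbon and leaves the methyl on the alkene carbon next to the quaternary centre; C4 and C5 are not involved.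

**Step 14**
Reactant: 17
Product: 18, the primary alcohol (TBDPS removed)
Conditions: TBAF, AcOH, THF, 0→23 °C
Reagents that add atoms: none
Why: fluoride cleavage of the silyl ether; AcOH buffering protects the enone.

**Step 15**
Reactant: 18
Product: 19, the primary iodide
Conditions: PPh3, I2, imidazole, CH2Cl2, 0 °C
Reagents that add atoms: iodine, II
Why: Appel-type SN2 iodination of a primary alcohol.

**Step 16**
Reactants: 19; 20, 3-bromofuran-2(5H)-one
Product: 21, cyclolinteinone
Conditions: (i) 19, Zn, LiCl, TMSCl/BrCH2CH2Br (activation), THF, 40 °C; (ii) 20, Pd(PPh3)4 (5 mol %), THF, 23 °C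
Reagents that add atoms: none
Why: Knochel-type alkylzinc formation (enone tolerated) then Negishi sp3–sp2 coupling at the vinyl bromide; no stereocentres are touched.

## Compound list
1 | 3-(TBDPSO)propan-1-ol | OCCCO[Si](c1ccccc1)(c1ccccc1)C(C)(C)C | starting material
2 | 3-(TBDPSO)propanal | O=CCCO[Si](c1ccccc1)(c1ccccc1)C(C)(C)C | intermediate
3 | 1-bromo-1-methylcyclopropane | CC1(Br)CC1 | starting material
4 | 3-(TBDPSO)-1-(1-methylcyclopropyl)propan-1-ol | CC1(CC1)C(O)CCO[Si](c1ccccc1)(c1ccccc1)C(C)(C)C | intermediate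
5 | (E)-1-bromo-6-(TBDPSO)-3-methylhex-3-ene | BrCC/C(C)=C/CCO[Si](c1ccccc1)(c1ccccc1)C(C)(C)C | intermediate
6 | (1-methylcyclopropyl)methanol | OCC1(C)CC1 | starting material
7 | 1-methylcyclopropane-1-carbaldehyde | O=CC1(C)CC1 | intermediate
8 | (E)-4-methyl-1-(1-methylcyclopropyl)-7-(TBDPSO)hept-4-en-1-ol | CC1(CC1)C(O)CC/C(C)=C/CCO[Si](c1ccccc1)(c1ccccc1)C(C)(C)C | intermediate
9 | (3E,7E)-1-bromo-10-(TBDPSO)-3,7-dimethyldeca-3,7-diene | BrCC/C(C)=C/CC/C(C)=C/CCO[Si](c1ccccc1)(c1ccccc1)C(C)(C)C | intermediate
10 | (3E,7E)-1-iodo-10-(TBDPSO)-3,7-dimethyldeca-3,7-diene | ICC/C(C)=C/CC/C(C)=C/CCO[Si](c1ccccc1)(c1ccccc1)C(C)(C)C | intermediate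
11 | (R)-3-methylcyclohexanone | C[C@@H]1CCCC(=O)C1 | starting material
12 | (R)-trimethyl[(5-methylcyclohex-1-en-1-yl)oxy]silane | C[C@@H]1CCC=C(O[Si](C)(C)C)C1 | intermediate
13 | (R)-5-methylcyclohex-2-en-1-one | C[C@@H]1CC=CC(=O)C1 | intermediate
14 | (5R,6S)-6-[chain]-5-methylcyclohex-2-en-1-one | C[C@@H]1CC=CC(=O)[C@H]1CC/C(C)=C/CC/C(C)=C/CCO[Si](c1ccccc1)(c1ccccc1)C(C)(C)C | intermediate
15 | (5R,6R)-6-methyl-6-[chain]-5-methylcyclohex-2-en-1-one | C[C@@H]1CC=CC(=O)[C@]1(C)CC/C(C)=C/CC/C(C)=C/CCO[Si](c1ccccc1)(c1ccccc1)C(C)(C)C | intermediate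
16 | tertiary allylic alcohol (1-methyl-1-ol; carbinol unspecified) | C[C@@H]1CC=CC(C)(O)[C@]1(C)CC/C(C)=C/CC/C(C)=C/CCO[Si](c1ccccc1)(c1ccccc1)C(C)(C)C | intermediate
17 | (4R,5R)-enone, OTBDPS chain | C[C@@H]1CC(=O)C=C(C)[C@]1(C)CC/C(C)=C/CC/C(C)=C/CCO[Si](c1ccccc1)(c1ccccc1)C(C)(C)C | intermediate
18 | (4R,5R)-4-[(3E,7E)-10-hydroxy-3,7-dimethyldeca-3,7-dien-1-yl]-3,4,5-trimethylcyclohex-2-en-1-one | C[C@@H]1CC(=O)C=C(C)[C@]1(C)CC/C(C)=C/CC/C(C)=C/CCO | intermediate
19 | corresponding 10-iodide | C[C@@H]1CC(=O)C=C(C)[C@]1(C)CC/C(C)=C/CC/C(C)=C/CCI | intermediate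
20 | 3-bromofuran-2(5H)-one | BrC1=CCOC1=O | starting material
21 | cyclolinteinone, (4R,5R)-4-[(3E,7E)-3,7-dimethyl-10-(2-oxo-2,5-dihydrofuran-3-yl)deca-3,7-dien-1-yl]-3,4,5-trimethylcyclohex-2-en-1-one | C[C@@H]1CC(=O)C=C(C)[C@]1(C)CC/C(C)=C/CC/C(C)=C/CCC1=CC(=O)OC1 | target

## Totals
Total steps: 16. Longest linear sequence: 13 (steps 1, 2, 3, 5, 6, 7, 10–16).

## Three steps most likely to fail
1. **Step 10 (alkylation of the enolate with the large, unactivated homoallylic iodide; E2, low conversion, dialkylation).**
   Fallback: use the short commercial handle 4-bromo-2-methylbut-1-ene, or TMS-homopropargyl iodide, in steps 10–13. Then build the E-trisubstituted alkenes on the ring by Zr-carboalumination/Negishi iteration, replacing enolate alkylation with sp2–sp3 cross-coupling.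
2. **Step 11 (diastereoselectivity of quaternisation anti to C5-Me; the wrong C4 epimer is the risk).**
   Fallback: run the double alkylation on enantioenriched (R)-3-ethoxy-5-methylcyclohex-2-enone, which has a rigid planar enolate, resolved as a menthyl vinylogous ester. Then use Stork–Danheiser MeLi/H3O+ to reach enone 17 directly, replacing steps 12–13.
3. **Step 16 (Negishi of the functionalised alkylzinc with 3-bromobutenolide; conjugate addition, butenolide sensitivity).**
   Fallback: Ni-catalysed reductive cross-electrophile coupling of iodide 19 with 3-bromobutenolide (radical alkyl–Ni pathway, no organozinc).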